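## The problem

Compound 11 is a single six-membered carbocycle with no ring fusion. C1 is a fully substituted carbinol carbon carrying the tertiary hydroxyl and the two-carbon chain C7–C8, C4 is the ring ketone, and O8 is esterified with hexadecanoic acid. A mirror plane runs through C1 and C4, so the molecule has no stereocentre; any stereocentre that arises on the way is transient, can steer nothing and only has to be erased. What must be built is a quaternary oxygenated carbon placed 1,4 to a carbonyl group, a dissonant relationship that aldol or Michael logic does not deliver directly. The delicate groups are the tertiary alcohol (ionisation and dehydration under strong acid or prolonged heating) and the long-chain primary ester, which would not survive alkoxide bases or hot nucleophilic salts and therefore belongs at the end. The primary hydroxyl must also be told apart from the tertiary one. The enabling feature is that both ring arms leaving C1 (C2–C3–C4, and C6–C5 plus one carboxyl carbon that is later extruded) are three-carbon acrylate units. The C1–C2 bond joins a ketone carbon to an acrylate β-carbon, two centres that are both electrophilic and can be bonded only after electron injection. Once that bond exists, the C1 oxygen lies γ to an ester carbonyl and closes a five-membered lactone, which masks the tertiary alcohol and makes C4 the acyl acceptor for ring closure at C4–C5.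

## Retrosynthesis

**Ester C–O bond.** The acyl–O8 bond of 11 is cut first, giving diol 9 and palmitoyl chloride 10. The fatty ester cannot be carried through enolate chemistry or hot chloride, so it goes on last. The forward reaction only has to distinguish a primary from a hindered tertiary hydroxyl.

**Benzyl–O8 bond.** Diol 9 is traced to benzyl ether 8. O8 needs a mask that tolerates cathodic reduction, tert-butoxide and hot chloride, and that leaves under neutral conditions sparing the ketone and the tertiary alcohol. A benzyl ether meets this and is already present in the commercial aldehyde 1, so no protection step is spent.

**C5–carboxyl bond (retrosynthetic addition).** A methoxycarbonyl group is placed on C5 of 8, giving β-keto ester 6; the forward loss passes through carboxylate 7. This group is what allows the ring to be closed by acyl substitution. It must later come off without acid, since acid would endanger the tertiary carbinol.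

**C4–C5 bond.** The ring of 6 is opened between the ketone carbon C4 and the ester-bearing C5, and the C1 oxygen is joined to C4 as a lactone, giving 5. This cut is preferred over opening the ring at C1, because it keeps C1 fully assembled and uses its oxygen as an internal leaving group. Compound 5 has one small ring instead of the carbocycle, and both of its carbonyls are at the acid oxidation level. The forward step is a six-membered Claisen-type closure that must end at a single β-keto ester.

**C1–C2 bond and lactone O–acyl bond (key).** Lactone 5 is opened to hydroxy diester 4 and then cut between C1 and C2, giving keto ester 3 and methyl acrylate 2. The cut is attractive because 4 has two identical arms, so it does not matter which arm lactonises. Both fragments are electrophiles, so the forward step must be a reductive union, with cross-coupling favoured over self-coupling of either partner.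

**C1–C6 bond.** Keto ester 3 is cut between the ketone carbon and its α-methylene into aldehyde 1 and a second molecule of 2. The aldehyde carbon must react as an acyl anion, which is the task of carbene-catalysed conjugate hydroacylation. Thus 1 supplies C1, C7 and C8, and two molecules of 2 supply C2–C6 plus the carbon later lost as carbon dioxide.

## Roads not taken

**Alternative 1: Prins capture as a spiro-1,3-dioxane.**
- Cut: C7–C8 and C1–O.
- Forward key step: the exocyclic alkene of 4-methylenecyclohexan-1-one A1 attacks acid-activated formaldehyde A2. The tertiary cation at C1 is trapped by the oxygen of a second molecule of A2, closing 1,3-dioxaspiro[5.5]undecan-9-one A3. Cleavage of the formal would give 9, and the last step would be as in the chosen route.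
- Merits: the ring is bought, both oxygens and the chain arrive in one operation, and the whole sequence is about three steps from A1. It needs no special equipment.
- Weak points: A1 has an enolisable ketone that can be hydroxymethylated by A2 under the same acid. The C1 cation can lose a proton instead of being trapped, and the exocyclic double bond can migrate into the ring. The methylene acetal of A3 is among the most acid-resistant acetals, and the acid needed to open it regenerates the very C1 cation that leads to dehydration. A1 itself has to be made in about two steps from a mono-protected dione.
- Comparison: this road is shorter. The chosen plan sets against it that each bond is formed with an unambiguous site of reaction, and that the tertiary carbinol is never exposed to strong acid.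

**Alternative 2: both ring oxygens from one molecule of dioxygen.**
- Cut: the C1–O and C4–O bonds.
- Forward key step: 1-[2-(benzyloxy)ethyl]cyclohexa-1,3-diene A4 adds dioxygen A5 in its photosensitised singlet state across C1 and C4, giving endoperoxide A6. Base-induced Kornblum–DeLaMare rearrangement would give 4-[2-(benzyloxy)ethyl]-4-hydroxycyclohex-2-en-1-one A7, and one hydrogenation would give 9.
- Merits: the 1,4-dioxygen pattern is placed exactly, the conditions are mild, and only two steps separate A6 from 9, against three from 5 to 9 in the chosen route.
- Weak points: A4 is not commercial. Dehydration or isomerisation routes to it give mixtures of diene isomers, and it tends to aromatise or dimerise. The ene reaction at the allylic C–H bonds of A4 competes with the cycloaddition, and a peroxide has to be handled. The total is about seven steps.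
- Comparison: the end game of this road is shorter, and a photoreactor is no more demanding than an electrolysis cell. The chosen plan sets against it a key-step precursor made in one step from commercial materials with no isomer problem.

**Alternative 3: [3+3] annulation of an acetone dianion equivalent.**
- Cut: C2–C3 and C5–C6.
- Forward key step: the azaenolate of acetone N,N-dimethylhydrazone A8 is alkylated by 2-[2-(benzyloxy)ethyl]-2-(chloromethyl)oxirane A9. A second deprotonation at the other methyl group and opening of the epoxide at its CH2 terminus close the ring to hydrazone A10, and mild hydrolysis would give 8.
- Merits: the carbocycle and the C1 oxygen are made in one pot. No carboxyl carbon is installed and then removed, and the road joins the chosen route at 8.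
- Weak points: A9 needs three to four steps. The ring closure is an endo epoxide opening that must beat exo attack at the quaternary carbon, and also intermolecular alkylation. The second deprotonation has to take place at the unsubstituted methyl group. The total is about seven steps.
- Comparison: this road is more convergent and better in redox economy. The chosen plan sets against it simple starting materials and a key step with no regiochemical choice.

Key step: step 2

Assumption: 11 is achiral, so lactone 5 is carried as a racemate and β-keto ester 6 as a mixture of diastereomers and enol form; these centres disappear by step 4.

## Steps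

Step 1
Reactants: 1 3-(benzyloxy)propanal; 2 methyl acrylate
Product: 3 methyl 6-(benzyloxy)-4-oxohexanoate
Conditions: 3-benzyl-5-(2-hydroxyethyl)-4-methylthiazolium chloride (10 mol%), Et3N (0.5 equiv), 2 (1.5 equiv), 1,4-dioxane, 80 °C, slow addition of 1
Reagents that add atoms: none
Why: Stetter reaction; the thiazolium carbene turns the aldehyde carbon of 1 into a Breslow-type acyl anion equivalent that adds 1,4 to 2 and releases the catalyst, giving the 1,4-keto ester; aliphatic aldehydes and acrylates are standard partners, and slow addition of 1 should limit acyloin formation and base-induced loss of the β-benzyloxy group.

Step 2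
Reactants: 3 methyl 6-(benzyloxy)-4-oxohexanoate; 2 methyl acrylate
Product: 5 methyl 3-[2-(2-(benzyloxy)ethyl)-5-oxotetrahydrofuran-2-yl]propanoate (racemic), via open-chain hydroxy diester alkoxide 4 (not isolated)
Conditions: constant-current electrolysis (about 3 F/mol), carbon-fibre cathode, Pt anode, divided cell, Et4NOTs, Me3SiCl (3 equiv), 2 (2 equiv), DMF, 0–20 °C; then 1 M HCl work-up
Reagents that add atoms: none
Why: This is the cathodic hydrocoupling of a dialkyl ketone with an acrylate in the presence of Me3SiCl, a known reaction type; its closest relatives are the electroreductive ketone–acrylate lactonisation and the same coupling driven by SmI2 (samarium diiodide, divalent samarium). One electron enters the more easily reduced partner (the acrylate, or the ketone once activated by the silyl chloride), the radical anion bonds C1 of 3 to the β-carbon of 2, and a second electron gives the ester enolate, which is silylated or protonated. The tertiary alkoxide of 4 (or its silyl ether on acid work-up) attacks an ester carbonyl in a 5-exo-trig acyl substitution and closes the γ-lactone with loss of methoxide. Both arms on C1 of 4 are identical methyl propanoate chains, so lactonisation on either arm gives the same compound. The quaternary carbon of 5 is a stereocentre formed with no controlling element, so 5 is racemic; this is immaterial because the centre becomes the achiral C1 of 11. The selectivity needed is cross-coupling over acrylate hydrodimerisation, pinacol formation and plain reduction of the ketone; the hindered dialkyl ketone pairs poorly with itself, the silyl chloride traps the oxyanions, and 2 is used in modest excess. The benzyl ether and the ester of 3 are reduced only at more negative potentials and should remain untouched.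

Step 3
Reactants: 5 methyl 3-[2-(2-(benzyloxy)ethyl)-5-oxotetrahydrofuran-2-yl]propanoate
Product: 6 methyl 5-[2-(benzyloxy)ethyl]-5-hydroxy-2-oxocyclohexane-1-carboxylate (racemic, mixture of cis and trans isomers and enol form)
Conditions: KOtBu (2.2 equiv), THF (0.05 M), 0 °C to rt; AcOH quench
Reagents that add atoms: none
Why: Dieckmann condensation with the lactone as acyl acceptor; the enolate of the methyl ester arm (C5) attacks the lactone carbonyl (C4) in a 6-exo-trig closure and releases the C1 oxygen as a tertiary alkoxide. The opposite mode (lactone enolate onto the methyl ester) gives a bridged keto lactone that cannot form a stabilised enolate and is reopened by methoxide to the same product, so all material should collect as the stabilised enolate of 6; the hydroxyl is γ to both carbonyls, so no β-elimination is possible.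

Step 4
Reactants: 6 methyl 5-[2-(benzyloxy)ethyl]-5-hydroxy-2-oxocyclohexane-1-carboxylate
Product: 8 4-[2-(benzyloxy)ethyl]-4-hydroxycyclohexan-1-one, via lithium β-keto carboxylate 7 (not isolated)
Conditions: LiCl (3 equiv), H2O (2 equiv), DMSO, 130 °C
Reagents that add atoms: none
Why: Krapcho demethoxycarbonylation; chloride removes the ester methyl group by SN2, carboxylate 7 loses carbon dioxide and the resulting enolate is protonated by water. The medium is essentially neutral, which suits the tertiary alcohol and the benzyl ether, and both stereocentres of 6 vanish.

Step 5
Reactants: 8 4-[2-(benzyloxy)ethyl]-4-hydroxycyclohexan-1-one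
Product: 9 4-hydroxy-4-(2-hydroxyethyl)cyclohexan-1-one
Conditions: H2 (1 atm), 10% Pd/C, EtOAc, rt
Reagents that add atoms: none
Why: Catalytic hydrogenolysis of a benzyl ether; an aliphatic ketone and a tertiary alcohol are not reduced over Pd/C at ambient pressure, and a non-alcoholic solvent avoids ketal formation.

Step 6
Reactants: 9 4-hydroxy-4-(2-hydroxyethyl)cyclohexan-1-one; 10 palmitoyl chloride
Product: 11 2-(1-hydroxy-4-oxocyclohexyl)ethyl hexadecanoate
Conditions: 10 (1.05 equiv), pyridine (2 equiv), CH2Cl2, 0 °C to rt
Reagents that add atoms: none
Why: Acylation of an alcohol with an acid chloride through the acylpyridinium ion; the unhindered primary hydroxyl reacts far faster than the tertiary one, which needs forcing conditions, so one equivalent at 0 °C should give the monoester only.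

## Compound list

1 | 3-(benzyloxy)propanal | O=CCCOCc1ccccc1 | starting material
2 | methyl acrylate | C=CC(=O)OC | starting material
3 | methyl 6-(benzyloxy)-4-oxohexanoate | COC(=O)CCC(=O)CCOCc1ccccc1 | intermediate
4 | dimethyl 4-[2-(benzyloxy)ethyl]-4-hydroxyheptanedioate (formed as its tertiary alkoxide or O-trimethylsilyl ether, not isolated) | COC(=O)CCC(O)(CCOCc1ccccc1)CCC(=O)OC | intermediate
5 | methyl 3-[2-(2-(benzyloxy)ethyl)-5-oxotetrahydrofuran-2-yl]propanoate (racemic) | COC(=O)CCC1(CCOCc2ccccc2)CCC(=O)O1 | intermediate
6 | methyl 5-[2-(benzyloxy)ethyl]-5-hydroxy-2-oxocyclohexane-1-carboxylate (racemic, diastereomer mixture) | COC(=O)C1CC(O)(CCOCc2ccccc2)CCC1=O | intermediate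
7 | lithium 5-[2-(benzyloxy)ethyl]-5-hydroxy-2-oxocyclohexane-1-carboxylate (not isolated) | [Li+].[O-]C(=O)C1CC(O)(CCOCc2ccccc2)CCC1=O | intermediate
8 | 4-[2-(benzyloxy)ethyl]-4-hydroxycyclohexan-1-one | O=C1CCC(O)(CCOCc2ccccc2)CC1 | intermediate
9 | 4-hydroxy-4-(2-hydroxyethyl)cyclohexan-1-one | O=C1CCC(O)(CCO)CC1 | intermediate
10 | palmitoyl chloride (hexadecanoyl chloride) | CCCCCCCCCCCCCCCC(=O)Cl | starting material
11 | 2-(1-hydroxy-4-oxocyclohexyl)ethyl hexadecanoate | CCCCCCCCCCCCCCCC(=O)OCCC1(O)CCC(=O)CC1 | target

## Step count and risk

Total step count: 6. Longest linear sequence: 6 steps (1 to 11).

**Step 2 (key step).** The current may be consumed by hydrodimerisation or oligomerisation of the acrylate, or by two-electron reduction of the ketone to the secondary alcohol. The reason is that an unactivated dialkyl ketone is harder to reduce than the acrylate, so the cross reaction depends on the silyl chloride and on the concentration ratio. The fallback sets out from 3 and forms the same C1–C2 bond by polar addition. Methyl propiolate and LDA in THF at −78 °C give lithium methyl propiolate F4, which adds to the ketone of 3 while the ester is left alone at this temperature. The product is dimethyl 4-[2-(benzyloxy)ethyl]-4-hydroxyhept-2-ynedioate F5, as its lithium alkoxide. On warming, or with a trace of TsOH, it lactonises onto the saturated arm only, because the linear alkynoate arm cannot be reached, and gives methyl 3-[2-(2-(benzyloxy)ethyl)-5-oxotetrahydrofuran-2-yl]prop-2-ynoate F6. Hydrogenation of the triple bond (H2, 5% Rh/Al2O3, EtOAc, conditions that spare benzyl ethers) returns to the route at 5.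

**Step 1.** Base-induced β-elimination of the benzyloxy group from the aldehyde, and acyloin self-condensation, may outrun the conjugate addition. Aldehyde 1 has an acidic α-CH2 next to a β-leaving group, and acrylates are only moderate Stetter acceptors. The fallback sets out from 1. Pinnick oxidation (NaClO2, NaH2PO4, 2-methyl-2-butene, t-BuOH/H2O) gives 3-(benzyloxy)propanoic acid F1. Oxalyl chloride with catalytic DMF gives 3-(benzyloxy)propanoyl chloride F2. Acylation of (3-methoxy-3-oxopropyl)zinc iodide F3 (from methyl 3-iodopropanoate and Zn dust, catalysed by Pd(PPh3)4 in THF) with F2 forms the same ketone and returns to the route at 3.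

**Step 4.** Thermal or DMSO-assisted dehydration of the tertiary carbinol may set in at the temperature the chloride dealkylation needs. The fallback sets out from 6 and replaces nucleophilic dealkylation by hydrolysis. LiOH in THF/H2O at 0 °C to rt gives the same carboxylate 7. Acidification to about pH 4 and warming to 40–50 °C should bring about loss of carbon dioxide and return to the route at 8. No new compound is involved.

**Step 6.** Site selectivity may erode, by acylation or HCl-promoted elimination at the tertiary hydroxyl when excess acid chloride or long reaction times are used. The fallback sets out from 9 and activates the alcohol instead of the acid: Mitsunobu esterification with hexadecanoic acid, PPh3 and DIAD in THF at 0 °C. This can engage only the primary hydroxyl and arrives directly at 11. No new compound is involved.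

The Dieckmann closure (step 3) is judged less exposed than these, because every Claisen mode open to 5 is reversible and leads to the one stabilised enolate of 6.

## Further compounds

F1 | step 1 | 3-(benzyloxy)propanoic acid | OC(=O)CCOCc1ccccc1
F2 | step 1 | 3-(benzyloxy)propanoyl chloride | O=C(Cl)CCOCc1ccccc1
F3 | step 1 | (3-methoxy-3-oxopropyl)zinc iodide | COC(=O)CC[Zn]I
F4 | step 2 | lithium methyl propiolate (lithium 3-methoxy-3-oxoprop-1-yn-1-ide) | [Li]C#CC(=O)OC
F5 | step 2 | dimethyl 4-[2-(benzyloxy)ethyl]-4-hydroxyhept-2-ynedioate (racemic, formed as its lithium alkoxide) | COC(=O)C#CC(O)(CCOCc1ccccc1)CCC(=O)OC
F6 | step 2 | methyl 3-[2-(2-(benzyloxy)ethyl)-5-oxotetrahydrofuran-2-yl]prop-2-ynoate (racemic) | COC(=O)C#CC1(CCOCc2ccccc2)CCC(=O)O1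
F0 | step 4 | none | none
F0 | step 6 | none | none
A1 | alternative 1 | 4-methylenecyclohexan-1-one | C=C1CCC(=O)CC1
A2 | alternative 1 | formaldehyde | C=O
A3 | alternative 1 | 1,3-dioxaspiro[5.5]undecan-9-one | O=C1CCC2(CC1)CCOCO2
A4 | alternative 2 | 1-[2-(benzyloxy)ethyl]cyclohexa-1,3-diene | C(COCc1ccccc1)C1=CC=CCC1
A5 | alternative 2 | dioxygen (used in its singlet state) | O=O
A6 | alternative 2 | 1-[2-(benzyloxy)ethyl]-2,3-dioxabicyclo[2.2.2]oct-5-ene (racemic, one enantiomer drawn) | C(COCc1ccccc1)[C@]12OO[C@H](C=C1)CC2
A7 | alternative 2 | 4-[2-(benzyloxy)ethyl]-4-hydroxycyclohex-2-en-1-one (racemic) | O=C1C=CC(O)(CCOCc2ccccc2)CC1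
A8 | alternative 3 | acetone N,N-dimethylhydrazone | CC(C)=NN(C)C
A9 | alternative 3 | 2-[2-(benzyloxy)ethyl]-2-(chloromethyl)oxirane (racemic) | ClCC1(CCOCc2ccccc2)CO1
A10 | alternative 3 | 4-[2-(benzyloxy)ethyl]-4-hydroxycyclohexan-1-one N,N-dimethylhydrazone | CN(C)N=C1CCC(O)(CCOCc2ccccc2)CC1
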